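**Strategy.** The cyclohexane ring is disconnected at C4–C5, the bond between the quaternary CMe2 carbon and the CHBr carbon (locants follow the cyclohexyl acetate name). The ring triad C5(Br)–C4(Me2)–C3(Cl) is read as a masked 3-hydroxy-2,2-dimethyl ketone, so the ring is closed by a reductive aldol cyclisation. Copper hydride converts the methacryloyl end of an acyclic dienone aldehyde into the fully substituted C4 enolate, which adds to the C5 aldehyde. One operation should give the ring, the quaternary carbon and an axial C5 carbinol trans to the C1 acetate. The precursor already holds the (S)-acetate and the (Z)-alkylidene. Two invertive halogenations and a silyl ether to bromide exchange complete the target.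

Key step: step 7

Remark: C1 bears OAc, C2 the alkylidene (C1′, C2′), C3 Cl, C4 the two methyl groups, C5 Br, and C6 is CH2. "Upper face" is the face of the C1 acetate. TBS = tert-butyldimethylsilyl. Copper species are drawn without phosphine ligands.

Step 1
Reactants: 1 ethyl 3,3-diethoxypropanoate; 2 tert-butyldimethyl(prop-2-yn-1-yloxy)silane
Product: 5 6-(TBSO)-1,1-diethoxyhex-4-yn-3-one, via Weinreb amide 3 (not isolated), via lithium acetylide 4 (not isolated)
Conditions: MeNHOMe·HCl, i-PrMgCl, THF, −20 °C; then 4 (from 2, n-BuLi, THF, −78 °C), −20 → 0 °C; aq NH4Cl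
Reagents that add atoms: N,O-dimethylhydroxylamine hydrochloride, CNOC.Cl (its atoms stay only in 3)
Why: One-pot Weinreb ketone synthesis, in which the magnesium amide turns ester 1 into amide 3 and the chelated tetrahedral adduct of 3 and acetylide 4 stops the addition at the ynone.

Step 2
Reactants: 5 6-(TBSO)-1,1-diethoxyhex-4-yn-3-one
Product: 6 (3S)-6-(TBSO)-1,1-diethoxyhex-4-yn-3-ol
Conditions: RuCl[(S,S)-TsDPEN](p-cymene) (1 mol %), KOH (2 mol %), i-PrOH, 25 °C
Reagents that add atoms: none
Why: Noyori asymmetric transfer hydrogenation of an alkynyl ketone, in which the alkyne takes the place of the aryl group of aryl ketones, so the (S,S)-catalyst should give the (S)-carbinol that becomes C1.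

Step 3
Reactants: 6 (3S)-6-(TBSO)-1,1-diethoxyhex-4-yn-3-ol
Product: 7 (3S,4Z)-6-(TBSO)-1,1-diethoxy-4-(tributylstannyl)hex-4-en-3-ol
Conditions: [Cp*RuCl]4 (1.25 mol %), Bu3SnH, CH2Cl2, 25 °C
Reagents that add atoms: tributyltin hydride, CCCC[SnH](CCCC)CCCC
Why: Ruthenium-catalysed trans-hydrostannation of a propargylic alcohol, in which the free OH steers tin to the proximal alkyne carbon and anti addition places tin cis to CH2OTBS, fixing the later C2=C1′ geometry.

Step 4
Reactants: 7 (3S,4Z)-6-(TBSO)-1,1-diethoxy-4-(tributylstannyl)hex-4-en-3-ol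
Product: 8 (3S,4Z)-6-(TBSO)-1,1-diethoxy-4-(tributylstannyl)hex-4-en-3-yl acetate
Conditions: Ac2O, pyridine, DMAP (cat.), CH2Cl2, 0 → 25 °C
Reagents that add atoms: acetic anhydride, CC(=O)OC(C)=O
Why: DMAP-catalysed acetylation installs the acetate of the target early, so C1 needs no protecting group.

Step 5
Reactants: 8 (3S,4Z)-6-(TBSO)-1,1-diethoxy-4-(tributylstannyl)hex-4-en-3-yl acetate; 9 methacryloyl chloride
Product: 10 (3S,4Z)-4-[2-(TBSO)ethylidene]-1,1-diethoxy-6-methyl-5-oxohept-6-en-3-yl acetate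
Conditions: Pd2(dba)3 (2.5 mol %), P(2-furyl)3 (10 mol %), BHT (trace), THF, 45 °C
Reagents that add atoms: none
Why: Stille acylation proceeds with retention of alkene geometry, and oxidative addition of zerovalent palladium to the acyl chloride should be much faster than ionisation of the hindered secondary allylic acetate.

Step 6
Reactants: 10 (3S,4Z)-4-[2-(TBSO)ethylidene]-1,1-diethoxy-6-methyl-5-oxohept-6-en-3-yl acetate
Product: 11 (3S,4Z)-4-[2-(TBSO)ethylidene]-6-methyl-1,5-dioxohept-6-en-3-yl acetate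
Conditions: TESOTf, 2,6-lutidine, CH2Cl2, 0 °C; then H2O
Reagents that add atoms: water, O
Why: Silyl triflate with a hindered pyridine activates acetals of aldehydes selectively, and water then frees the aldehyde under non-acidic conditions that spare the TBS ether, the acetate and the dienone.

Step 7
Reactants: 11 (3S,4Z)-4-[2-(TBSO)ethylidene]-6-methyl-1,5-dioxohept-6-en-3-yl acetate
Product: 13 (1S,2Z,5S)-2-[2-(TBSO)ethylidene]-5-hydroxy-4,4-dimethyl-3-oxocyclohexyl acetate, via copper enolate 12 (not isolated)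
Conditions: [(Ph3P)CuH]6 (0.2 equiv), toluene, −40 °C; aq NH4Cl
Reagents that add atoms: none
Why: Copper hydride adds 1,4 to the unsubstituted CH2 terminus of the methacryloyl unit, far faster than to the β-substituted C2=C1′ enone or to the aldehyde, and gives the fully substituted enolate 12, whose C4 attacks the C5 aldehyde. The reaction type is the known tandem conjugate reduction–intramolecular aldol (reductive aldol cyclisation) of enone carbonyl compounds with phosphine copper hydrides. The six-membered ring closes in the 6-(enolendo)-exo-trig mode, favoured by the Baldwin rules. The only new stereocentre, C5, is set by a closed Zimmerman–Traxler array in which copper bridges both oxygens: this needs a gauche O–C5–C4–C3 arrangement, that is an axial C5–O bond, and the C1 acetate stays equatorial to avoid a 1,3-diaxial contact, so the 1,5-trans (5S) alcohol should result. Enolate regiochemistry is secured because hydride delivery and not deprotonation creates it and the ketone has no other α-hydrogen, while the low temperature and weakly basic medium hold back β-elimination of acetate from the aldehyde. C4 is not stereogenic, so the quaternary carbon raises no selectivity issue.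

Step 8
Reactants: 13 (1S,2Z,5S)-2-[2-(TBSO)ethylidene]-5-hydroxy-4,4-dimethyl-3-oxocyclohexyl acetate
Product: 14 (1S,2Z,5R)-5-bromo-2-[2-(TBSO)ethylidene]-4,4-dimethyl-3-oxocyclohexyl acetate
Conditions: CBr4, PPh3, CH2Cl2, 0 → 25 °C
Reagents that add atoms: carbon tetrabromide, BrC(Br)(Br)Br
Why: Appel reaction with inversion, in which bromide displaces the axial oxyphosphonium group and gives the equatorial (5R) bromide cis to the acetate, while the C3 ketone disfavours cationic methyl shifts from C4.

Step 9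
Reactants: 14 (1S,2Z,5R)-5-bromo-2-[2-(TBSO)ethylidene]-4,4-dimethyl-3-oxocyclohexyl acetate
Product: 15 (1S,2E,3S,5R)-5-bromo-2-[2-(TBSO)ethylidene]-3-hydroxy-4,4-dimethylcyclohexyl acetate (same geometry, CH2OTBS cis to C3)
Conditions: NaBH4, CeCl3·7H2O, MeOH, −78 → −40 °C
Reagents that add atoms: none
Why: Luche reduction gives 1,2-reduction only, and the axial C4 methyl group shields the upper face, so hydride should enter axially from below and give the equatorial (3S) allylic alcohol.

Step 10
Reactants: 15 (1S,2E,3S,5R)-5-bromo-2-[2-(TBSO)ethylidene]-3-hydroxy-4,4-dimethylcyclohexyl acetate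
Product: 16 (1S,2Z,3R,5R)-5-bromo-3-chloro-2-[2-(TBSO)ethylidene]-4,4-dimethylcyclohexyl acetate
Conditions: PPh3, (Cl3C)2CO, CH2Cl2, −20 → 0 °C
Reagents that add atoms: hexachloroacetone, ClC(Cl)(Cl)C(=O)C(Cl)(Cl)Cl
Why: Appel-type chlorination of an allylic alcohol with inversion, in which the equatorial leaving group lies in the nodal plane of the alkene (poor alignment for ionisation or SN2′), neither neighbour carries a hydrogen for elimination, and relief of A1,3 strain with the cis CH2OTBS group favours the axial (3R) chloride.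

Step 11
Reactants: 16 (1S,2Z,3R,5R)-5-bromo-3-chloro-2-[2-(TBSO)ethylidene]-4,4-dimethylcyclohexyl acetate
Product: 17 (1S,2Z,3R,5R)-5-bromo-2-(2-bromoethylidene)-3-chloro-4,4-dimethylcyclohexyl acetate
Conditions: Ph3PBr2, CH2Cl2, 0 → 25 °C
Reagents that add atoms: triphenylphosphine dibromide, BrP(Br)(c1ccccc1)(c1ccccc1)c1ccccc1
Why: Triphenylphosphine dibromide converts primary TBS ethers directly into bromides through the alkoxyphosphonium salt, and SN2 at the primary allylic carbon keeps the alkene geometry and leaves the hindered secondary halides and the acetate untouched.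

**Compound list**
1 | ethyl 3,3-diethoxypropanoate | CCOC(=O)CC(OCC)OCC | starting material
2 | tert-butyldimethyl(prop-2-yn-1-yloxy)silane | C#CCO[Si](C)(C)C(C)(C)C | starting material
3 | 3,3-diethoxy-N-methoxy-N-methylpropanamide (Weinreb amide) | CCOC(CC(=O)N(C)OC)OCC | intermediate
4 | lithium 3-(TBSO)prop-1-yn-1-ide (lithium acetylide) | [Li]C#CCO[Si](C)(C)C(C)(C)C | intermediate
5 | 6-(TBSO)-1,1-diethoxyhex-4-yn-3-one | CCOC(CC(=O)C#CCO[Si](C)(C)C(C)(C)C)OCC | intermediate
6 | (3S)-6-(TBSO)-1,1-diethoxyhex-4-yn-3-ol | O[C@@H](CC(OCC)OCC)C#CCO[Si](C)(C)C(C)(C)C | intermediate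
7 | (3S,4Z)-6-(TBSO)-1,1-diethoxy-4-(tributylstannyl)hex-4-en-3-ol | O[C@@H](CC(OCC)OCC)/C([Sn](CCCC)(CCCC)CCCC)=C/CO[Si](C)(C)C(C)(C)C | intermediate
8 | (3S,4Z)-6-(TBSO)-1,1-diethoxy-4-(tributylstannyl)hex-4-en-3-yl acetate | CC(=O)O[C@@H](CC(OCC)OCC)/C([Sn](CCCC)(CCCC)CCCC)=C/CO[Si](C)(C)C(C)(C)C | intermediate
9 | methacryloyl chloride (2-methylprop-2-enoyl chloride) | CC(=C)C(=O)Cl | starting material
10 | (3S,4Z)-4-[2-(TBSO)ethylidene]-1,1-diethoxy-6-methyl-5-oxohept-6-en-3-yl acetate | CC(=O)O[C@@H](CC(OCC)OCC)/C(C(=O)C(C)=C)=C/CO[Si](C)(C)C(C)(C)C | intermediate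
11 | (3S,4Z)-4-[2-(TBSO)ethylidene]-6-methyl-1,5-dioxohept-6-en-3-yl acetate | CC(=O)O[C@@H](CC=O)/C(C(=O)C(C)=C)=C/CO[Si](C)(C)C(C)(C)C | intermediate
12 | copper enolate Me2C=C(OCu)– formed from 11 by hydride addition | CC(=O)O[C@@H](CC=O)/C(C(O[Cu])=C(C)C)=C/CO[Si](C)(C)C(C)(C)C | intermediate
13 | (1S,2Z,5S)-2-[2-(TBSO)ethylidene]-5-hydroxy-4,4-dimethyl-3-oxocyclohexyl acetate | CC(=O)O[C@H]1C[C@H](O)C(C)(C)C(=O)/C1=C\CO[Si](C)(C)C(C)(C)C | intermediate
14 | (1S,2Z,5R)-5-bromo-2-[2-(TBSO)ethylidene]-4,4-dimethyl-3-oxocyclohexyl acetate | CC(=O)O[C@H]1C[C@@H](Br)C(C)(C)C(=O)/C1=C\CO[Si](C)(C)C(C)(C)C | intermediate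
15 | (1S,2E,3S,5R)-5-bromo-2-[2-(TBSO)ethylidene]-3-hydroxy-4,4-dimethylcyclohexyl acetate | CC(=O)O[C@H]1C[C@@H](Br)C(C)(C)[C@@H](O)/C1=C\CO[Si](C)(C)C(C)(C)C | intermediate
16 | (1S,2Z,3R,5R)-5-bromo-3-chloro-2-[2-(TBSO)ethylidene]-4,4-dimethylcyclohexyl acetate | CC(=O)O[C@H]1C[C@@H](Br)C(C)(C)[C@H](Cl)/C1=C\CO[Si](C)(C)C(C)(C)C | intermediate
17 | (1S,2Z,3R,5R)-5-bromo-2-(2-bromoethylidene)-3-chloro-4,4-dimethylcyclohexyl acetate | CC(=O)O[C@H]1C[C@@H](Br)C(C)(C)[C@H](Cl)/C1=C\CBr | target

Total step count: 11. Longest linear sequence: 11 steps (1 or 2 to 17).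

**Steps most likely to fail**

**Step 8.**
- What may go wrong: backside attack next to the quaternary carbon may be too slow. Anti-periplanar loss of the axial oxyphosphonium group with an axial C6 hydrogen, or participation of the C1 acetate, may then take over.
- The fallback sets out from 13 and returns at 14. It makes the C–Br bond at an sp2 carbon and sets C5 by delivery of hydrogen.
- Dess–Martin oxidation gives (1S,2Z)-2-[2-(TBSO)ethylidene]-4,4-dimethyl-3,5-dioxocyclohexyl acetate F1.
- The less hindered, non-conjugated C5 ketone condenses with 1,2-bis(tert-butyldimethylsilyl)hydrazine (Sc(OTf)3 cat.) to give (1S,2Z)-5-[2-(tert-butyldimethylsilyl)hydrazinylidene]-2-[2-(TBSO)ethylidene]-4,4-dimethyl-3-oxocyclohexyl acetate F2.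
- Barton vinyl bromide synthesis (Br2, 2-tert-butyl-1,1,3,3-tetramethylguanidine) gives (1S,6Z)-3-bromo-6-[2-(TBSO)ethylidene]-4,4-dimethyl-5-oxocyclohex-2-en-1-yl acetate F3. This is the only possible regioisomer, since C4 has no hydrogen.
- Cobalt-catalysed hydrogen-atom-transfer hydrogenation (Co(acac)2, t-BuOOH, Et3SiH, 1,4-cyclohexadiene) reduces the alkenyl bromide to the alkyl bromide. The α-bromo radical should take hydrogen from the lower face, opposite the axial C4 methyl group, which leaves bromine equatorial as in 14.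

**Step 10.**
- What may go wrong: chloride may attack at C1′ with allylic shift, or ionisation may erode stereochemical fidelity at the hindered C3.
- The fallback sets out from 15 and returns at 17. It places chlorine next to a ketone, where substitution is accelerated and the configuration can equilibrate, and then rebuilds the side chain.
- Ozonolysis (O3, CH2Cl2/MeOH, −78 °C; Me2S) gives (1S,3R,5R)-5-bromo-3-hydroxy-4,4-dimethyl-2-oxocyclohexyl acetate F4.
- PPh3/hexachloroacetone gives (1S,3S,5R)-5-bromo-3-chloro-4,4-dimethyl-2-oxocyclohexyl acetate F5. Its axial chloride is also the thermodynamic epimer of the α-chloro ketone.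
- Vinylmagnesium bromide/CeCl3 at −78 °C adds to the ketone faster than to the acetate and gives (1S,3S,5R)-5-bromo-3-chloro-2-ethenyl-2-hydroxy-4,4-dimethylcyclohexyl acetate F6 (either C2 epimer serves).
- PBr3 (Et2O, 0 °C) converts the tertiary allylic alcohol by SN2′ into 17. The CH2Br group should turn to the side of the axial C3–Cl bond to avoid A1,3 strain with the equatorial acetate.

**Step 7.**
- What may go wrong: the copper species may enolise the aldehyde, followed by β-elimination of acetate. Simple conjugate reduction without ring closure, or weak facial control at C5, is also possible.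
- The fallback sets out from 10 and returns at 13. It makes the enolate from a carbon–bromine bond with divalent chromium instead of by hydride addition.
- RhCl(PPh3)3/Et3SiH 1,4-hydrosilylation of the methacryloyl unit gives (3S,4Z)-4-[2-(TBSO)ethylidene]-1,1-diethoxy-6-methyl-5-[(triethylsilyl)oxy]hept-5-en-3-yl acetate F7.
- NBS gives (3S,4Z)-6-bromo-4-[2-(TBSO)ethylidene]-1,1-diethoxy-6-methyl-5-oxoheptan-3-yl acetate F8.
- Acetal cleavage as in step 6 gives (3S,4Z)-6-bromo-4-[2-(TBSO)ethylidene]-6-methyl-1,5-dioxoheptan-3-yl acetate F9.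
- CrCl2 (THF, 25 °C) closes the ring in an intramolecular chromium Reformatsky reaction. It is aldehyde-selective and non-basic, and it again proceeds through a closed chair array, to give 13.

**Further compounds**
F1 | step 8 | (1S,2Z)-2-[2-(TBSO)ethylidene]-4,4-dimethyl-3,5-dioxocyclohexyl acetate | CC(=O)O[C@H]1CC(=O)C(C)(C)C(=O)/C1=C\CO[Si](C)(C)C(C)(C)C
F2 | step 8 | (1S,2Z)-5-[2-(tert-butyldimethylsilyl)hydrazinylidene]-2-[2-(TBSO)ethylidene]-4,4-dimethyl-3-oxocyclohexyl acetate | CC(=O)O[C@H]1CC(=NN[Si](C)(C)C(C)(C)C)C(C)(C)C(=O)/C1=C\CO[Si](C)(C)C(C)(C)C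
F3 | step 8 | (1S,6Z)-3-bromo-6-[2-(TBSO)ethylidene]-4,4-dimethyl-5-oxocyclohex-2-en-1-yl acetate | CC(=O)O[C@H]1C=C(Br)C(C)(C)C(=O)/C1=C\CO[Si](C)(C)C(C)(C)C
F4 | step 10 | (1S,3R,5R)-5-bromo-3-hydroxy-4,4-dimethyl-2-oxocyclohexyl acetate | CC(=O)O[C@H]1C[C@@H](Br)C(C)(C)[C@@H](O)C1=O
F5 | step 10 | (1S,3S,5R)-5-bromo-3-chloro-4,4-dimethyl-2-oxocyclohexyl acetate | CC(=O)O[C@H]1C[C@@H](Br)C(C)(C)[C@H](Cl)C1=O
F6 | step 10 | (1S,3S,5R)-5-bromo-3-chloro-2-ethenyl-2-hydroxy-4,4-dimethylcyclohexyl acetate | CC(=O)O[C@H]1C[C@@H](Br)C(C)(C)[C@H](Cl)C1(O)C=C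
F7 | step 7 | (3S,4Z)-4-[2-(TBSO)ethylidene]-1,1-diethoxy-6-methyl-5-[(triethylsilyl)oxy]hept-5-en-3-yl acetate | CC(=O)O[C@@H](CC(OCC)OCC)/C(C(O[Si](CC)(CC)CC)=C(C)C)=C/CO[Si](C)(C)C(C)(C)C
F8 | step 7 | (3S,4Z)-6-bromo-4-[2-(TBSO)ethylidene]-1,1-diethoxy-6-methyl-5-oxoheptan-3-yl acetate | CC(=O)O[C@@H](CC(OCC)OCC)/C(C(=O)C(C)(C)Br)=C/CO[Si](C)(C)C(C)(C)C
F9 | step 7 | (3S,4Z)-6-bromo-4-[2-(TBSO)ethylidene]-6-methyl-1,5-dioxoheptan-3-yl acetate | CC(=O)O[C@@H](CC=O)/C(C(=O)C(C)(C)Br)=C/CO[Si](C)(C)C(C)(C)C
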